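## Retrosynthetic overview

1. The target is epicatechin-(4β→6)-epicatechin-(4β→6)-epicatechin. The last C–C bond, C4(top)–C6(middle), is made by SN1-type Friedel–Crafts alkylation of a bromo-capped lower dimer (from (−)-epicatechin) with a top-unit chroman-4-ol, followed by global hydrogenolysis.
2. The top unit is built de novo. Its ring A arrives as 3,5-bis(benzyloxy)benzyne and is fused onto an open-chain syn-glycolate aldol amide; one operation makes O1–C8a and C4a–C4 and closes ring C as a chroman-4-one, which is then reduced at C4.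
3. Enabling feature: in ring A of the top unit the two fusion atoms C8a (bearing O1) and C4a (bearing C4) are ortho neighbours, and C4a is flanked by the C5 oxygen. This is the pattern a 3-alkoxyaryne gives when an O-nucleophile adds at the far carbon and the anion at the near carbon is trapped; O1 and C4 are the ends of the open chain O1–C2–C3–C4.
4. Because the O1–C2 bond is never broken, the syn-aldol pair (C2, C3) becomes the 2,3-cis arrangement directly; C4 of each upper unit is relayed from C3 by attack trans to the 3-oxygen.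
5. Ring order: all rings of the middle and bottom units are bought with epicatechin; ring B of the top unit comes with aldehyde 12; ring A and ring C of the top unit are installed together in the key step.

Key step: step 9

Remark: alcohols 21 and 22 are carried as C4-epimer mixtures (C4 left undefined in their SMILES) because both epimers ionise to the same cation in step 12; 6 and 11 are taken as catalogue compounds.

## Route

Step 1
Reactants: 1 (−)-epicatechin
Product: 2 5,7,3',4'-tetra-O-benzyl-(−)-epicatechin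
Conditions: BnBr (4.5 equiv), K2CO3, DMF, 0 °C to rt
Reagents that add atoms: benzyl bromide, BrCc1ccccc1
Why: Williamson etherification of the four phenols with a carbonate base should leave the much less acidic secondary 3-OH free and touches no stereocentre.

Step 2
Reactants: 2 5,7,3',4'-tetra-O-benzyl-(−)-epicatechin
Product: 3 8-bromo-5,7,3',4'-tetra-O-benzylepicatechin
Conditions: NBS (1.0 equiv), CH2Cl2, −40 °C to rt
Reagents that add atoms: N-bromosuccinimide, O=C1CCC(=O)N1Br
Why: Electrophilic aromatic bromination of the phloroglucinol-type ring A should occur at the less hindered C8 and not at C6, which lies between two benzyloxy groups.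

Step 3
Reactants: 3 8-bromo-5,7,3',4'-tetra-O-benzylepicatechin
Product: 4 8-bromo-4β-(2-ethoxyethoxy)-5,7,3',4'-tetra-O-benzylepicatechin
Conditions: DDQ (2 equiv), 2-ethoxyethanol (5 equiv), CH2Cl2, rt
Reagents that add atoms: 2-ethoxyethanol, CCOCCO
Why: Benzylic oxidation by hydride abstraction from the C4 methylene with DDQ, the ring-A-stabilised cation being captured by the alcohol trans to the 3-OH, should set the 4β (3,4-trans) ether by substrate control.

Step 4
Reactants: 4 8-bromo-4β-(2-ethoxyethoxy)-5,7,3',4'-tetra-O-benzylepicatechin; 3 8-bromo-5,7,3',4'-tetra-O-benzylepicatechin (4 equiv, excess recovered)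
Product: 5 bromo-capped lower dimer 8-bromo-tetra-O-benzylepicatechin-(4β→6)-8-bromo-tetra-O-benzylepicatechin
Conditions: Me3SiOTf (0.2 equiv), CH2Cl2, −78 to −40 °C; aq. NaHCO3
Reagents that add atoms: none
Why: SN1-type Friedel–Crafts alkylation (the standard interflavan coupling) in which the Lewis acid ionises the C4 ether of 4 and C6 of 3, the only free ring-A position because C8 is brominated, attacks trans to the 3-OH to give the 4β→6 bond, the excess of 3 suppressing self-condensation of 4.

Step 5
Reactants: 6 3,5-bis(benzyloxy)phenol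
Product: 7 2-bromo-3,5-bis(benzyloxy)phenol
Conditions: NBS (1.0 equiv), iPr2NH (0.1 equiv), CH2Cl2, −40 to 0 °C
Reagents that add atoms: N-bromosuccinimide, O=C1CCC(=O)N1Br
Why: Amine-mediated NBS bromination delivers bromine ortho to a free phenol through a hydrogen-bonded N-bromoamine, so substitution should occur at C2, between the OH and a benzyloxy group, and not at C4 between the two benzyloxy groups.

Step 6
Reactants: 7 2-bromo-3,5-bis(benzyloxy)phenol
Product: 10 3,5-bis(benzyloxy)-2-(trimethylsilyl)phenyl trifluoromethanesulfonate, via aryl trimethylsilyl ether 8 (not isolated), via lithium 2-silylphenoxide 9 (not isolated)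
Conditions: (Me3Si)2NH, THF, 70 °C, then evaporate; n-BuLi (1.1 equiv), THF, −78 °C; Tf2O (1.2 equiv), −78 °C to rt
Reagents that add atoms: hexamethyldisilazane, C[Si](C)(C)N[Si](C)(C)C; triflic anhydride, O=S(=O)(OS(=O)(=O)C(F)(F)F)C(F)(F)F
Why: Standard three-stage preparation of an ortho-silylaryl triflate by O-silylation, bromine–lithium exchange with anionic 1,3-silyl migration from O to C (retro-Brook rearrangement) and triflation of the lithium phenoxide so released.

Step 7
Reactants: 11 (S)-4-benzyl-3-[2-(benzyloxy)acetyl]oxazolidin-2-one; 12 3,4-bis(benzyloxy)benzaldehyde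
Product: 14 (S)-4-benzyl-3-[(2S,3R)-2-(benzyloxy)-3-[3,4-bis(benzyloxy)phenyl]-3-hydroxypropanoyl]oxazolidin-2-one, via Z-dibutylboron enolate 13 (not isolated)
Conditions: Bu2BOTf (1.2 equiv), Et3N (1.4 equiv), CH2Cl2, −78 to 0 °C; then 12, −78 to 0 °C; pH 7 buffer, MeOH, 30% H2O2, 0 °C
Reagents that add atoms: none
Why: Evans syn-aldol reaction in which the Z-boron enolate reacts through a closed Zimmerman–Traxler transition state on the face away from the benzyl group of the auxiliary, setting the (2S,3R) syn pair that becomes C3 and C2 of the top unit.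

Step 8
Reactants: 14 (S)-4-benzyl-3-[(2S,3R)-2-(benzyloxy)-3-[3,4-bis(benzyloxy)phenyl]-3-hydroxypropanoyl]oxazolidin-2-one
Product: 15 (2S,3R)-2-(benzyloxy)-3-[3,4-bis(benzyloxy)phenyl]-3-hydroxy-N-methoxy-N-methylpropanamide
Conditions: MeNHOMe·HCl (3 equiv), AlMe3 (3 equiv), CH2Cl2, −20 to 0 °C; 1 M HCl work-up
Reagents that add atoms: N,O-dimethylhydroxylamine hydrochloride, CNOC.Cl
Why: Aluminium-amide transamination of the aldol imide (Weinreb amide formation), assisted by the free β-hydroxyl, should release the auxiliary without epimerisation or retro-aldol cleavage.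

Step 9
Reactants: 15 (2S,3R)-2-(benzyloxy)-3-[3,4-bis(benzyloxy)phenyl]-3-hydroxy-N-methoxy-N-methylpropanamide; 10 3,5-bis(benzyloxy)-2-(trimethylsilyl)phenyl trifluoromethanesulfonate (1.5 equiv)
Product: 20 (2R,3S)-3,5,7-tris(benzyloxy)-2-[3,4-bis(benzyloxy)phenyl]chroman-4-one (2,3-cis), via potassium alkoxide 16 (not isolated), via 3,5-bis(benzyloxy)benzyne 17 (not isolated), via ortho-alkoxy aryl anion 18 (not isolated), via tetrahedral hemiaminal alkoxide 19 (not isolated)
Conditions: KH (1.05 equiv), 18-crown-6 (3 equiv), THF, 0 °C; then 10, KF (3 equiv), 0 °C to rt; AcOH (5 equiv), THF, −40 °C, then pH 7 buffer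
Reagents that add atoms: none
Why: Proposed new method: fluoride converts 10 into aryne 17, alkoxide 16 adds to the aryne carbon remote from the flanking benzyloxy group (making O1–C8a), and the aryl anion 18 formed next to that benzyloxy group attacks the Weinreb carbonyl (making C4a–C4) to give adduct 19, which releases ketone 20 on acidic quench. The closest known reaction type is the aryne annulation of salicylates and 2-aminobenzoates to xanthones and acridones (O- or N-arylation followed by intramolecular acylation of the aryl anion); what is new is an aliphatic secondary alkoxide carrying an amide electrophile. Ring C closes by 6-exo-trig attack of the aryl carbanion on the amide carbonyl, and ring A is delivered intact by the aryne. No stereocentre is created in the product, and C2 and C3 are retained because neither the O1–C2 bond nor any bond at C3 is broken, so the syn-aldol pair maps onto the 2,3-cis arrangement without inversion. The step needs regioselective O-attack on the unsymmetrical aryne, secured by the inductive and distortion effect of the benzyloxy group next to the triple bond, and C-acylation instead of protonation of the aryl anion, secured by a preformed alkoxide in an aprotic medium and a six-membered closure. The base-sensitive cis-3-alkoxy ketone is protected because the N-methoxy-N-methyl hemiaminal alkoxide should persist until the cold acetic acid quench.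

Step 10
Reactants: 20 (2R,3S)-3,5,7-tris(benzyloxy)-2-[3,4-bis(benzyloxy)phenyl]chroman-4-one
Product: 21 (2R,3R)-3,5,7-tris(benzyloxy)-2-[3,4-bis(benzyloxy)phenyl]chroman-4-ol (C4 epimer mixture)
Conditions: NaBH4 (1.5 equiv), CeCl3·7H2O (1.2 equiv), MeOH/THF, −40 to −20 °C
Reagents that add atoms: none
Why: Luche reduction under nearly neutral conditions at low temperature should be faster than enolisation, so C2 and C3 are kept, and hydride is expected to add anti to the pseudo-axial 3-benzyloxy group although the C4 configuration is not needed.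

Step 11
Reactants: 21 (2R,3R)-3,5,7-tris(benzyloxy)-2-[3,4-bis(benzyloxy)phenyl]chroman-4-ol
Product: 22 (2R,3R)-8-bromo-3,5,7-tris(benzyloxy)-2-[3,4-bis(benzyloxy)phenyl]chroman-4-ol (C4 epimer mixture)
Conditions: NBS (1.0 equiv), NaHCO3 (solid), CH2Cl2, −78 to −40 °C
Reagents that add atoms: N-bromosuccinimide, O=C1CCC(=O)N1Br
Why: Electrophilic aromatic bromination at C8 as in step 2 caps the most nucleophilic position of ring A, so that the top unit cannot act as a C8 nucleophile in step 12.

Step 12
Reactants: 22 (2R,3R)-8-bromo-3,5,7-tris(benzyloxy)-2-[3,4-bis(benzyloxy)phenyl]chroman-4-ol; 5 bromo-capped lower dimer (2 equiv, excess recovered)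
Product: 23 protected trimer 3-O-benzyl-8-bromo-tetra-O-benzylepicatechin-(4β→6)-8-bromo-tetra-O-benzylepicatechin-(4β→6)-8-bromo-tetra-O-benzylepicatechin
Conditions: Me3SiOTf (0.3 equiv), 4 Å molecular sieves, CH2Cl2, −78 to −30 °C, 22 added over 2 h; Et3N quench
Reagents that add atoms: none
Why: SN1-type Friedel–Crafts alkylation as in step 4, in which the Lewis acid ionises the benzylic C4–OH of 22 with loss of water (taken up by the molecular sieves) and C6 of the middle unit of 5, the only unsubstituted ring-A position of 5, attacks the cation trans to the 3-benzyloxy and 2-aryl groups, setting the 4β stereocentre by substrate control from C3.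

Step 13
Reactants: 23 protected trimer
Product: 24 epicatechin-(4β→6)-epicatechin-(4β→6)-epicatechin (target)
Conditions: H2 (1 atm), Pd(OH)2/C, Et3N (3.3 equiv), THF/MeOH/H2O, rt; filtration under argon, lyophilisation
Reagents that add atoms: none
Why: Hydrogenolysis over Pd(OH)2/C should cleave the thirteen benzyl ethers and, with Et3N as HBr acceptor, the three aryl C–Br bonds without touching any stereocentre.

## Compound list

1 | (−)-epicatechin, (2R,3R)-2-(3,4-dihydroxyphenyl)chromane-3,5,7-triol | Oc1cc(O)c2c(c1)O[C@H](c1ccc(O)c(O)c1)[C@H](O)C2 | starting material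
2 | 5,7,3',4'-tetra-O-benzyl-(−)-epicatechin, (2R,3R)-5,7-bis(benzyloxy)-2-[3,4-bis(benzyloxy)phenyl]chroman-3-ol | C(c1ccccc1)Oc1cc(OCc2ccccc2)c2c(c1)O[C@H](c1ccc(OCc3ccccc3)c(OCc3ccccc3)c1)[C@H](O)C2 | intermediate
3 | 8-bromo-5,7,3',4'-tetra-O-benzylepicatechin (2R,3R) | C(c1ccccc1)Oc1cc(OCc2ccccc2)c2c(c1Br)O[C@H](c1ccc(OCc3ccccc3)c(OCc3ccccc3)c1)[C@H](O)C2 | intermediate
4 | 8-bromo-4β-(2-ethoxyethoxy)-5,7,3',4'-tetra-O-benzylepicatechin (2R,3R,4S; 4-alkoxy trans to 3-OH) | C(c1ccccc1)Oc1cc(OCc2ccccc2)c2c(c1Br)O[C@H](c1ccc(OCc3ccccc3)c(OCc3ccccc3)c1)[C@H](O)[C@H]2OCCOCC | intermediate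
5 | bromo-capped lower dimer, 8-bromo-tetra-O-benzylepicatechin-(4β→6)-8-bromo-tetra-O-benzylepicatechin (both 3-OH free; C6 of the upper unit unsubstituted) | c1c(OCc2ccccc2)c(Br)c2c(c1OCc1ccccc1)[C@H](c1c(OCc3ccccc3)c(Br)c3c(c1OCc1ccccc1)C[C@@H](O)[C@@H](c1ccc(OCc4ccccc4)c(OCc4ccccc4)c1)O3)[C@@H](O)[C@@H](c1ccc(OCc3ccccc3)c(OCc3ccccc3)c1)O2 | intermediate
6 | 3,5-bis(benzyloxy)phenol | Oc1cc(OCc2ccccc2)cc(OCc2ccccc2)c1 | starting material
7 | 2-bromo-3,5-bis(benzyloxy)phenol | Oc1cc(OCc2ccccc2)cc(OCc2ccccc2)c1Br | intermediate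
8 | [2-bromo-3,5-bis(benzyloxy)phenoxy]trimethylsilane | C[Si](C)(C)Oc1cc(OCc2ccccc2)cc(OCc2ccccc2)c1Br | intermediate (not isolated)
9 | lithium 3,5-bis(benzyloxy)-2-(trimethylsilyl)phenoxide | [Li+].[O-]c1cc(OCc2ccccc2)cc(OCc2ccccc2)c1[Si](C)(C)C | intermediate (not isolated)
10 | 3,5-bis(benzyloxy)-2-(trimethylsilyl)phenyl trifluoromethanesulfonate | FC(F)(F)S(=O)(=O)Oc1cc(OCc2ccccc2)cc(OCc2ccccc2)c1[Si](C)(C)C | intermediate
11 | (S)-4-benzyl-3-[2-(benzyloxy)acetyl]oxazolidin-2-one | O=C(COCc1ccccc1)N1C(=O)OC[C@@H]1Cc1ccccc1 | starting material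
12 | 3,4-bis(benzyloxy)benzaldehyde | O=Cc1ccc(OCc2ccccc2)c(OCc2ccccc2)c1 | starting material
13 | Z-dibutylboron enolate of 11 | CCCCB(CCCC)O/C(=C\OCc1ccccc1)N1C(=O)OC[C@@H]1Cc1ccccc1 | intermediate (not isolated)
14 | (S)-4-benzyl-3-[(2S,3R)-2-(benzyloxy)-3-[3,4-bis(benzyloxy)phenyl]-3-hydroxypropanoyl]oxazolidin-2-one | O[C@H](c1ccc(OCc2ccccc2)c(OCc2ccccc2)c1)[C@H](OCc1ccccc1)C(=O)N1C(=O)OC[C@@H]1Cc1ccccc1 | intermediate
15 | (2S,3R)-2-(benzyloxy)-3-[3,4-bis(benzyloxy)phenyl]-3-hydroxy-N-methoxy-N-methylpropanamide | O[C@H](c1ccc(OCc2ccccc2)c(OCc2ccccc2)c1)[C@H](OCc1ccccc1)C(=O)N(C)OC | intermediate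
16 | potassium alkoxide of 15 | [K+].[O-][C@H](c1ccc(OCc2ccccc2)c(OCc2ccccc2)c1)[C@H](OCc1ccccc1)C(=O)N(C)OC | intermediate (not isolated)
17 | 3,5-bis(benzyloxy)benzyne (1,2-didehydro-3,5-bis(benzyloxy)benzene) | C1#CC(OCc2ccccc2)=CC(OCc2ccccc2)=C1 | intermediate (not isolated)
18 | aryl anion (potassium salt) formed by O-arylation of 16, carbanion between the new ether oxygen and a benzyloxy group | [K+].[c-]1c(OCc2ccccc2)cc(OCc2ccccc2)cc1O[C@H](c1ccc(OCc2ccccc2)c(OCc2ccccc2)c1)[C@H](OCc1ccccc1)C(=O)N(C)OC | intermediate (not isolated)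
19 | tetrahedral adduct, potassium 3,5,7-tris(benzyloxy)-2-[3,4-bis(benzyloxy)phenyl]-4-[methoxy(methyl)amino]chroman-4-olate (C2 and C3 as in 20) | [K+].C(c1ccccc1)Oc1cc(OCc2ccccc2)c2c(c1)O[C@H](c1ccc(OCc3ccccc3)c(OCc3ccccc3)c1)[C@H](OCc1ccccc1)C2([O-])N(C)OC | intermediate (not isolated)
20 | (2R,3S)-3,5,7-tris(benzyloxy)-2-[3,4-bis(benzyloxy)phenyl]chroman-4-one (2,3-cis) | C(c1ccccc1)Oc1cc(OCc2ccccc2)c2c(c1)O[C@H](c1ccc(OCc3ccccc3)c(OCc3ccccc3)c1)[C@H](OCc1ccccc1)C2=O | intermediate
21 | (2R,3R)-3,5,7-tris(benzyloxy)-2-[3,4-bis(benzyloxy)phenyl]chroman-4-ol (2,3-cis; C4 epimer mixture) | C(c1ccccc1)Oc1cc(OCc2ccccc2)c2c(c1)O[C@H](c1ccc(OCc3ccccc3)c(OCc3ccccc3)c1)[C@H](OCc1ccccc1)C2O | intermediate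
22 | (2R,3R)-8-bromo-3,5,7-tris(benzyloxy)-2-[3,4-bis(benzyloxy)phenyl]chroman-4-ol (2,3-cis; C4 epimer mixture) | C(c1ccccc1)Oc1cc(OCc2ccccc2)c2c(c1Br)O[C@H](c1ccc(OCc3ccccc3)c(OCc3ccccc3)c1)[C@H](OCc1ccccc1)C2O | intermediate
23 | protected trimer, 3-O-benzyl-8-bromo-tetra-O-benzylepicatechin-(4β→6)-8-bromo-tetra-O-benzylepicatechin-(4β→6)-8-bromo-tetra-O-benzylepicatechin | C(c1ccccc1)Oc1cc(OCc2ccccc2)c2c(c1Br)O[C@H](c1ccc(OCc3ccccc3)c(OCc3ccccc3)c1)[C@H](OCc1ccccc1)[C@H]2c1c(OCc2ccccc2)c(Br)c2c(c1OCc1ccccc1)[C@H](c1c(OCc3ccccc3)c(Br)c3c(c1OCc1ccccc1)C[C@@H](O)[C@@H](c1ccc(OCc4ccccc4)c(OCc4ccccc4)c1)O3)[C@@H](O)[C@@H](c1ccc(OCc3ccccc3)c(OCc3ccccc3)c1)O2 | intermediate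
24 | epicatechin-(4β→6)-epicatechin-(4β→6)-epicatechin (CNP0163146.2) | Oc1cc(O)c2c(c1)O[C@H](c1ccc(O)c(O)c1)[C@H](O)[C@H]2c1c(O)cc2c(c1O)[C@H](c1c(O)cc3c(c1O)C[C@@H](O)[C@@H](c1ccc(O)c(O)c1)O3)[C@@H](O)[C@@H](c1ccc(O)c(O)c1)O2 | target

## Step count and risks

Total step count: 13. Longest linear sequence: 7 steps (6 → 7 → 10 → 20 → 21 → 22 → 23 → 24; the branch from 11 is equally long).

**Step 9 (proposed new method).** Several processes may defeat the annulation: protonation of the aryl anion, giving simple O-arylation; retro-aldol cleavage of the potassium alkoxide before the aryne is available; proton abstraction from a benzylic OCH2 by the aryl anion; and early collapse of the tetrahedral adduct, followed by base-mediated epimerisation at C3 or ring opening of the cis-3-alkoxy ketone. The fallback sets out from 15 (with 10) and makes the same two bonds in separate, known operations. The neutral alcohol 15 is O-arylated by the aryne under protic fluoride conditions (CsF, MeCN, rt; O–H insertion, the aryl anion being protonated) to give (2S,3R)-2-(benzyloxy)-3-[3,4-bis(benzyloxy)phenyl]-3-[3,5-bis(benzyloxy)phenoxy]-N-methoxy-N-methylpropanamide F1. Its Weinreb amide is reduced with LiAlH4 at −78 °C to (2S,3R)-2-(benzyloxy)-3-[3,4-bis(benzyloxy)phenyl]-3-[3,5-bis(benzyloxy)phenoxy]propanal F2. Chelation-activated intramolecular Friedel–Crafts hydroxyalkylation (MgBr2·OEt2, CH2Cl2, −40 °C) at either of the two equivalent ortho positions of the phloroglucinol-type ether then closes ring C. This comes back to the route at alcohol 21 and bypasses the base-sensitive ketone 20.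

**Step 12.** Alkylation at C6 of 5, which lies between two benzyloxy groups, may be slow. The cation from 22 could then be consumed by the free C6 of a second molecule of 22, or the acid could cleave the interflavan bond already present, wasting the dimer. The fallback reverses the order of assembly so that each Friedel–Crafts step uses a cheap monomer nucleophile in excess. It sets out from 4, which is exchanged with phenylmethanethiol and BF3·OEt2 into 8-bromo-4β-(benzylthio)-5,7,3',4'-tetra-O-benzylepicatechin F3. F3 (excess) is alkylated at C6 by 22 under hard Lewis-acid activation (BF3·OEt2, which leaves the thioether untouched) to give the top–middle dimer 4β-benzylthio ether F4. Thiophilic activation of F4 with AgBF4 in the presence of excess 3 forms the second interflavan bond and comes back to the route at 23.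

**Step 5.** Bromination para to the hydroxyl (between the two benzyloxy groups) or over-bromination may compete with clean ortho-bromination. The fallback sets out from 6 and uses directed metalation. Isopropyl isocyanate with Et3N gives 3,5-bis(benzyloxy)phenyl isopropylcarbamate F5. In-situ N-silylation (t-BuMe2SiOTf, TMEDA), ortho-lithiation with n-BuLi at −78 °C between the carbamate and a benzyloxy group and quenching with Me3SiCl give 3,5-bis(benzyloxy)-2-(trimethylsilyl)phenyl isopropylcarbamate F6. One-pot carbamate cleavage (Et2NH, DBU, MeCN) and triflation with PhNTf2 come back to the route at 10, bypassing 7.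

## Further compounds

F1 | step 9 | (2S,3R)-2-(benzyloxy)-3-[3,4-bis(benzyloxy)phenyl]-3-[3,5-bis(benzyloxy)phenoxy]-N-methoxy-N-methylpropanamide | C(c1ccccc1)Oc1cc(OCc2ccccc2)cc(c1)O[C@H](c1ccc(OCc3ccccc3)c(OCc3ccccc3)c1)[C@H](OCc1ccccc1)C(=O)N(C)OC
F2 | step 9 | (2S,3R)-2-(benzyloxy)-3-[3,4-bis(benzyloxy)phenyl]-3-[3,5-bis(benzyloxy)phenoxy]propanal | C(c1ccccc1)Oc1cc(OCc2ccccc2)cc(c1)O[C@H](c1ccc(OCc3ccccc3)c(OCc3ccccc3)c1)[C@H](OCc1ccccc1)C=O
F3 | step 12 | 8-bromo-4β-(benzylthio)-5,7,3',4'-tetra-O-benzylepicatechin | C(c1ccccc1)Oc1cc(OCc2ccccc2)c2c(c1Br)O[C@H](c1ccc(OCc3ccccc3)c(OCc3ccccc3)c1)[C@H](O)[C@H]2SCc1ccccc1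
F4 | step 12 | 3-O-benzyl-8-bromo-tetra-O-benzylepicatechin-(4β→6)-8-bromo-4β-(benzylthio)-tetra-O-benzylepicatechin | C(c1ccccc1)Oc1cc(OCc2ccccc2)c2c(c1Br)O[C@H](c1ccc(OCc3ccccc3)c(OCc3ccccc3)c1)[C@H](OCc1ccccc1)[C@H]2c1c(OCc2ccccc2)c(Br)c2c(c1OCc1ccccc1)[C@H](SCc1ccccc1)[C@@H](O)[C@@H](c1ccc(OCc3ccccc3)c(OCc3ccccc3)c1)O2
F5 | step 5 | 3,5-bis(benzyloxy)phenyl isopropylcarbamate | CC(C)NC(=O)Oc1cc(OCc2ccccc2)cc(OCc2ccccc2)c1
F6 | step 5 | 3,5-bis(benzyloxy)-2-(trimethylsilyl)phenyl isopropylcarbamate | CC(C)NC(=O)Oc1cc(OCc2ccccc2)cc(OCc2ccccc2)c1[Si](C)(C)C
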